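(The data are simulated with made-up constants; the scatter is artificial.)

The easy step is a count: each product takes up one reagent, so a flask charged with 0.500 equiv of reagent has room for 50.0% of its starting material as product. Free catalyst takes up starting material to give catalyst intermediate A, A binds reagent to give catalyst intermediate B, and B releases product and free catalyst, while reagent can also slip into the dormant form.

| flask | starting material | reagent | free catalyst | temperature | remark | time |
|---|---|---|---|---|---|---|
| amber | 7.5 mM | 0.50 equiv | 2 mol% | 95 °C | run made earlier |  |
| green | 23 mM | 0.50 equiv | 2 mol% | 128 °C | run made earlier |  |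
| red | 54 mM | 0.50 equiv | 2 mol% | 95 °C | run made earlier |  |
| violet | 42 mM | 0.50 equiv | 1.8 mol% | 128 °C | run made earlier |  |
| zeta | 60 mM | 0.500 equiv | 0.6 mol% | 80 °C |  | 3.0 h |
| theta | 42 mM | 0.500 equiv | 2 mol% | 110 °C |  | 3.0 h |
| alpha | 10 mM | 1.00 equiv | 2 mol% | 125 °C |  | 3.0 h |
| epsilon | 42 mM | 0.500 equiv | 3 mol% | 140 °C |  | 3.0 h |
| beta | 42 mM | 0.500 equiv | 2 mol% | 140 °C |  | 3.0 h |

| amber: time / h | amber: product / % | green: time / min | green: product / % | red: time / h | red: product / % | violet: time / min | violet: product / % |
|---|---|---|---|---|---|---|---|
| 0.833 | 0 | 6.00 | 1 | 0.833 | 3 | 20.0 | 5 |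
| 2.00 | 0 | 12.0 | 7 | 2.00 | 15 | 40.0 | 9 |
| 4.00 | 6 | 30.0 | 4 | 4.00 | 14 | 60.0 | 10 |
| 6.00 | 4 | 80.0 | 6 | 6.00 | 15 | 80.0 | 12 |

(standard deviation of a reading: 2 percentage points)

- the flasks put in order of amount of product, in percent of the starting material charged, best first, at 3.0 h (zeta / theta / alpha / epsilon / beta)
- the same order at 25 h (zeta / theta / alpha / epsilon / beta)
- the amount of product, in percent of the starting material charged of the flask you put first, at 3.0 h
- the amount of product, in percent of the starting material charged of the flask you put last, at 3.0 h

- steps thought possible: starting material + free catalyst -> catalyst intermediate A; catalyst intermediate B -> free catalyst + product; reagent + catalyst intermediate A <-> catalyst intermediate B; reagent <-> dormant form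

The last readings lie between 4% and 15%, short of that count. Let f be the capture share, the part of the reagent charge that has become product at the last reading: red gives 30.0%, violet 24.0%. These shares differ, but so does the catalyst concentration c, the starting concentration times the loading: 1.08 mM in red, 0.756 mM in violet. That suggests a race for reagent between catalyst and dormant form, and a capture constant σ = f/c, the capture share per unit of catalyst concentration, averaged over these two runs: 0.298 mM⁻¹.

The objection is that two noisy runs prove little. Green, however, reads 0.261 mM⁻¹, and at 128 °C against red's 95 °C no temperature effect shows through the scatter. Amber's last reading, 4%, is just twice the scatter, so amber stands too near the scatter to weigh against this.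

With σ, reckoned product is σ·c times the reagent equivalents. Epsilon gets 18.8%, theta and beta level at 12.5%, alpha 5.95% and zeta 5.36%. Zeta meets a second objection: it is cooler than red, and red stood at 3% after 0.833 h, so zeta may not flatten within 3.0 h and belongs below its figure, last. The order at 25 h lies beyond the readings, which end at 6.00 h, so this reckoning offers none.

The forecast holds that “More catalyst should scale the plateau up roughly in proportion”. It gives epsilon > theta > beta > alpha > zeta at 3.0 h and epsilon > beta > theta > alpha > zeta at 25 h, with 16% on top (range 12% to 22%) and 4% last (range 1.5% to 7%). The reckoning above differs: it puts epsilon higher, at 18.8%, and keeps theta and beta level.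

The flasks give epsilon > beta > theta > alpha > zeta at 3.0 h and epsilon > beta > alpha > theta > zeta at 25 h, with 24.5% on top and 1.89% last.

    starting material + free catalyst → catalyst intermediate A (k = 5.20 M⁻¹ min⁻¹, Ea = 88.0 kJ mol⁻¹)
    catalyst intermediate B → free catalyst + product (k = 1.20 min⁻¹, Ea = 108 kJ mol⁻¹)
    reagent + catalyst intermediate A ⇌ catalyst intermediate B (K = 380 M⁻¹, k = 58.0 M⁻¹ min⁻¹, Ea = 59.0 kJ mol⁻¹, ΔH = −68.0 kJ mol⁻¹)
    reagent ⇌ dormant form (K = 34.0, k = 0.0470 min⁻¹, Ea = 103 kJ mol⁻¹, ΔH = 21.0 kJ mol⁻¹)
    (constants at 110 °C)

In epsilon the product at 3.0 h is no end point. Removing the path from reagent to dormant form lifts epsilon's product from 24.5% to 50.0%, and a run ten times as long reaches 49.8%. At 3.00 h epsilon still holds 10.6 mM of dormant form, with 0.629% of its reagent, the limiting reagent, free. The reckoned 18.8% for epsilon lies below the flask's 24.5%, by a factor 1.30. For a neighbour of epsilon with 0.300 equiv of reagent, σ·c times those equivalents gives 11.2%; that flask gives 15.2%, a factor 1.36 above the reckoning.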